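**Plan** (chain numbered C1 at the guaiacyl ring to C7 at the S carbinol carbon)
- The enolised C3/C5 diketone is carried as a 3,5-disubstituted isoxazole whose ring atoms are C3, C4, C5, the C3 oxygen and a nitrogen in place of the C5 oxygen. This neutral ring protects the elimination-prone C7 oxygen until N–O scission and hydrolysis.
- Retrosynthetic cuts: C4–C5 together with the ring O–C3 bond (nitrile oxide plus terminal alkyne), C6–C7 (allylation of an aryl aldehyde), C3–C4 (aldehyde-to-alkyne homologation).
- Forward: 4-silyloxybenzaldehyde gives the C5–C7 hydroximoyl chloride (steps 1–5) and coniferyl aldehyde gives the C1–C4 enyne (steps 6–7). Step 8 joins them and closes the only ring made; steps 9–11 open the ring, hydrolyse and desilylate.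
- Stereochemistry: C7 (S) comes from reagent-controlled Brown allylation in step 1 and is not touched afterwards. The C1=C2 E alkene is bought with coniferyl aldehyde.

Key step: step 8

Remark on the chemistry: the C3=C4 enol geometry in the target formula is one depiction of a rapidly equilibrating enolised 1,3-diketone and is not a controllable stereo-element. The target is therefore taken as the (7S)-3,5-dione in its enol form and written with the formula given.

**Step 1**
Reactants: 1 4-(tert-butyldimethylsilyloxy)benzaldehyde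
Product: 3 (S)-1-[4-(tert-butyldimethylsilyloxy)phenyl]but-3-en-1-ol, via borinate ester 2 (not isolated)
Conditions: commercial (−)-Ipc2B(allyl) in pentane, Et2O, −78 °C; then pH 7 phosphate buffer, MeOH, 30% H2O2, 0 °C → rt
Reagents that add atoms: (−)-B-allyldiisopinocampheylborane, C=CCB([C@@H]1C[C@@H]2C[C@H]([C@H]1C)C2(C)C)[C@@H]1C[C@@H]2C[C@H]([C@H]1C)C2(C)C
Why: Brown allylboration through a closed chair (Zimmerman–Traxler) transition state, in which the isopinocampheyl groups of the (+)-α-pinene-derived reagent steer the allyl group to the Si face of the aldehyde, should create C7 with S configuration, and the buffered peroxide work-up frees the alcohol from borinate 2 without cleaving the aryl silyl ether.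

**Step 2**
Reactants: 3 (S)-1-[4-(tert-butyldimethylsilyloxy)phenyl]but-3-en-1-ol
Product: 4 (S)-tert-butyl{4-[1-(tert-butyldimethylsilyloxy)but-3-en-1-yl]phenoxy}dimethylsilane
Conditions: TBSCl, imidazole, DMF, rt
Reagents that add atoms: tert-butyldimethylsilyl chloride, CC(C)(C)[Si](C)(C)Cl
Why: imidazole-mediated O-silylation of a secondary alcohol breaks no bond at C7, so the configuration is retained.

**Step 3**
Reactants: 4 (S)-tert-butyl{4-[1-(tert-butyldimethylsilyloxy)but-3-en-1-yl]phenoxy}dimethylsilane
Product: 6 (S)-3-(tert-butyldimethylsilyloxy)-3-[4-(tert-butyldimethylsilyloxy)phenyl]propanal, via secondary ozonide 5 (not isolated)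
Conditions: O3, CH2Cl2, −78 °C (stopped at first excess); then PPh3, −78 °C → rt
Reagents that add atoms: ozone, [O-][O+]=O
Why: ozonolysis with reductive work-up cleaves the terminal alkene, which reacts far faster than the silyloxyarene, and the neutral conditions keep the β-silyloxy aldehyde from eliminating.

**Step 4**
Reactants: 6 (S)-3-(tert-butyldimethylsilyloxy)-3-[4-(tert-butyldimethylsilyloxy)phenyl]propanal
Product: 7 (S)-3-(tert-butyldimethylsilyloxy)-3-[4-(tert-butyldimethylsilyloxy)phenyl]propanal oxime (E/Z mixture)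
Conditions: NH2OH·HCl, NaOAc, EtOH/THF, rt
Reagents that add atoms: hydroxylamine hydrochloride, Cl.NO
Why: acetate-buffered oxime condensation is too mild to eliminate the β-silyloxy group, and the oxime geometry is irrelevant because both isomers converge in step 5.

**Step 5**
Reactants: 7 (S)-3-(tert-butyldimethylsilyloxy)-3-[4-(tert-butyldimethylsilyloxy)phenyl]propanal oxime
Product: 8 (S,Z)-3-(tert-butyldimethylsilyloxy)-3-[4-(tert-butyldimethylsilyloxy)phenyl]-N-hydroxypropanimidoyl chloride
Conditions: NCS, DMF, 0 °C → rt; used after aqueous work-up without chromatography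
Reagents that add atoms: N-chlorosuccinimide, O=C1CCC(=O)N1Cl
Why: electrophilic chlorination of the aldoxime carbon by NCS in DMF is the standard hydroximoyl chloride synthesis and is much faster than ring chlorination of the para-substituted aryl silyl ether.

**Step 6**
Reactants: 9 coniferyl aldehyde
Product: 10 (E)-3-[4-(tert-butyldimethylsilyloxy)-3-methoxyphenyl]prop-2-enal
Conditions: TBSCl, imidazole, CH2Cl2, rt
Reagents that add atoms: tert-butyldimethylsilyl chloride, CC(C)(C)[Si](C)(C)Cl
Why: phenol silylation removes the acidic proton that would quench the lithium reagent of step 7.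

**Step 7**
Reactants: 10 (E)-3-[4-(tert-butyldimethylsilyloxy)-3-methoxyphenyl]prop-2-enal
Product: 11 (E)-tert-butyl[4-(but-1-en-3-yn-1-yl)-2-methoxyphenoxy]dimethylsilane
Conditions: Me3SiCHN2, LiN(iPr)2, THF, −78 °C → rt; then H2O
Reagents that add atoms: trimethylsilyldiazomethane, C[Si](C)(C)C=[N+]=[N-]
Why: Colvin rearrangement (1,2-addition of lithiated trimethylsilyldiazomethane, Peterson-type loss of silanolate and N2, 1,2-hydride shift of the alkylidene carbene) turns the enal into the terminal enyne under aprotic, alkoxide-free conditions, whereas a methanolic carbonate homologation would add methanol across the enal system and strip the aryl silyl ether.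

**Step 8**
Reactants: 8 (S,Z)-3-(tert-butyldimethylsilyloxy)-3-[4-(tert-butyldimethylsilyloxy)phenyl]-N-hydroxypropanimidoyl chloride; 11 (E)-tert-butyl[4-(but-1-en-3-yn-1-yl)-2-methoxyphenoxy]dimethylsilane
Product: 14 (S,E)-3-{2-(tert-butyldimethylsilyloxy)-2-[4-(tert-butyldimethylsilyloxy)phenyl]ethyl}-5-{2-[4-(tert-butyldimethylsilyloxy)-3-methoxyphenyl]ethenyl}isoxazole, via copper acetylide 12 (not isolated), via nitrile oxide 13 (not isolated)
Conditions: CuSO4·5H2O (5 mol %), sodium ascorbate (15 mol %), KHCO3, THF/t-BuOH/H2O, rt; 8 added slowly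
Reagents that add atoms: none
Why: KHCO3 strips HCl from 8 to release nitrile oxide 13 slowly, while monovalent copper (from CuSO4 and ascorbate) converts the terminal alkyne of 11 into acetylide 12. The two combine stepwise through a six-membered copper metallacycle that contracts by reductive elimination to a 4-cuprated isoxazole, and protonolysis frees 14 and returns the catalyst; the closest known reaction type is the copper-catalysed cycloaddition of nitrile oxides with terminal alkynes to 3,5-disubstituted isoxazoles. The isoxazole ring closes as a formal [3+2] annulation in which the C4–C5 bond (nitrile oxide carbon to the terminal alkyne carbon) and the O–C3 bond (to the internal alkyne carbon) are made in separate events within the copper template. No stereocentre is created, and C7 is untouched because neither the weak base nor the neutral dipole can remove its hydrogen or expel its silyloxy group. The step needs chemoselectivity for the alkyne over the 1,2-disubstituted styrenyl alkene and 3,5-regioselectivity: the acetylide pathway is far faster than thermal addition to an internal alkene and gives only the 3,5-isomer, while slow addition of 8 keeps 13 dilute and suppresses furoxan formation.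

**Step 9**
Reactants: 14 (S,E)-3-{2-(tert-butyldimethylsilyloxy)-2-[4-(tert-butyldimethylsilyloxy)phenyl]ethyl}-5-{2-[4-(tert-butyldimethylsilyloxy)-3-methoxyphenyl]ethenyl}isoxazole
Product: 15 (1E,4Z,7S)-5-amino-7-(tert-butyldimethylsilyloxy)-1-[4-(tert-butyldimethylsilyloxy)-3-methoxyphenyl]-7-[4-(tert-butyldimethylsilyloxy)phenyl]hepta-1,4-dien-3-one
Conditions: Mo(CO)6, MeCN/H2O, 80 °C
Reagents that add atoms: none
Why: reductive N–O cleavage of an isoxazole by zerovalent molybdenum with water as the hydrogen source gives the chelated Z β-amino enone under neutral conditions and, unlike catalytic hydrogenation, leaves the C1=C2 alkene and the silyl ethers alone.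

**Step 10**
Reactants: 15 (1E,4Z,7S)-5-amino-7-(tert-butyldimethylsilyloxy)-1-[4-(tert-butyldimethylsilyloxy)-3-methoxyphenyl]-7-[4-(tert-butyldimethylsilyloxy)phenyl]hepta-1,4-dien-3-one
Product: 16 (1E,7S)-7-(tert-butyldimethylsilyloxy)-1-[4-(tert-butyldimethylsilyloxy)-3-methoxyphenyl]-7-[4-(tert-butyldimethylsilyloxy)phenyl]hept-1-ene-3,5-dione, as its C3 enol
Conditions: 0.5 M aq. oxalic acid, THF, rt
Reagents that add atoms: water, O
Why: acid-catalysed hydrolysis of a primary vinylogous amide (protonation at C4, addition of water to the C5 iminium, loss of ammonia) should give the enolised diketone, and the weak acid is not expected to ionise or eliminate the C7 silyl ether in the time needed.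

**Step 11**
Reactants: 16 (1E,7S)-7-(tert-butyldimethylsilyloxy)-1-[4-(tert-butyldimethylsilyloxy)-3-methoxyphenyl]-7-[4-(tert-butyldimethylsilyloxy)phenyl]hept-1-ene-3,5-dione
Product: 17 (1E,7S)-7-hydroxy-7-(4-hydroxyphenyl)-1-(4-hydroxy-3-methoxyphenyl)hept-1-ene-3,5-dione, as its C3 enol (target)
Conditions: Bu4NF/AcOH (1:1), THF, 0 °C → rt
Reagents that add atoms: none
Why: fluoride-driven cleavage of the two aryl and the one benzylic silyl ether, buffered with acetic acid so that the freed β-hydroxy ketone should neither dehydrate nor fragment by retro-aldol and C7 keeps its configuration.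

**Compound list**
1 | 4-(tert-butyldimethylsilyloxy)benzaldehyde | O=Cc1ccc(O[Si](C)(C)C(C)(C)C)cc1 | starting material
2 | (S)-1-[4-(tert-butyldimethylsilyloxy)phenyl]but-3-en-1-yl diisopinocampheylborinate | C=CC[C@H](OB([C@@H]1C[C@@H]2C[C@H]([C@H]1C)C2(C)C)[C@@H]1C[C@@H]2C[C@H]([C@H]1C)C2(C)C)c1ccc(O[Si](C)(C)C(C)(C)C)cc1 | intermediate
3 | (S)-1-[4-(tert-butyldimethylsilyloxy)phenyl]but-3-en-1-ol | C=CC[C@H](O)c1ccc(O[Si](C)(C)C(C)(C)C)cc1 | intermediate
4 | (S)-tert-butyl{4-[1-(tert-butyldimethylsilyloxy)but-3-en-1-yl]phenoxy}dimethylsilane | C=CC[C@H](O[Si](C)(C)C(C)(C)C)c1ccc(O[Si](C)(C)C(C)(C)C)cc1 | intermediate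
5 | 3-{(S)-2-(tert-butyldimethylsilyloxy)-2-[4-(tert-butyldimethylsilyloxy)phenyl]ethyl}-1,2,4-trioxolane (secondary ozonide, epimers at the ring carbon) | C1OC(C[C@H](O[Si](C)(C)C(C)(C)C)c2ccc(O[Si](C)(C)C(C)(C)C)cc2)OO1 | intermediate
6 | (S)-3-(tert-butyldimethylsilyloxy)-3-[4-(tert-butyldimethylsilyloxy)phenyl]propanal | O=CC[C@H](O[Si](C)(C)C(C)(C)C)c1ccc(O[Si](C)(C)C(C)(C)C)cc1 | intermediate
7 | (S)-3-(tert-butyldimethylsilyloxy)-3-[4-(tert-butyldimethylsilyloxy)phenyl]propanal oxime (E/Z mixture) | ON=CC[C@H](O[Si](C)(C)C(C)(C)C)c1ccc(O[Si](C)(C)C(C)(C)C)cc1 | intermediate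
8 | (S,Z)-3-(tert-butyldimethylsilyloxy)-3-[4-(tert-butyldimethylsilyloxy)phenyl]-N-hydroxypropanimidoyl chloride | O/N=C(\Cl)C[C@H](O[Si](C)(C)C(C)(C)C)c1ccc(O[Si](C)(C)C(C)(C)C)cc1 | intermediate
9 | coniferyl aldehyde, (E)-3-(4-hydroxy-3-methoxyphenyl)prop-2-enal | COc1cc(/C=C/C=O)ccc1O | starting material
10 | (E)-3-[4-(tert-butyldimethylsilyloxy)-3-methoxyphenyl]prop-2-enal | COc1cc(/C=C/C=O)ccc1O[Si](C)(C)C(C)(C)C | intermediate
11 | (E)-tert-butyl[4-(but-1-en-3-yn-1-yl)-2-methoxyphenoxy]dimethylsilane | COc1cc(/C=C/C#C)ccc1O[Si](C)(C)C(C)(C)C | intermediate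
12 | copper acetylide of 11 (monovalent copper) | COc1cc(/C=C/C#C[Cu])ccc1O[Si](C)(C)C(C)(C)C | intermediate
13 | (S)-3-(tert-butyldimethylsilyloxy)-3-[4-(tert-butyldimethylsilyloxy)phenyl]propanenitrile oxide | [O-][N+]#CC[C@H](O[Si](C)(C)C(C)(C)C)c1ccc(O[Si](C)(C)C(C)(C)C)cc1 | intermediate
14 | (S,E)-3-{2-(tert-butyldimethylsilyloxy)-2-[4-(tert-butyldimethylsilyloxy)phenyl]ethyl}-5-{2-[4-(tert-butyldimethylsilyloxy)-3-methoxyphenyl]ethenyl}isoxazole | COc1cc(/C=C/c2cc(C[C@H](O[Si](C)(C)C(C)(C)C)c3ccc(O[Si](C)(C)C(C)(C)C)cc3)no2)ccc1O[Si](C)(C)C(C)(C)C | intermediate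
15 | (1E,4Z,7S)-5-amino-7-(tert-butyldimethylsilyloxy)-1-[4-(tert-butyldimethylsilyloxy)-3-methoxyphenyl]-7-[4-(tert-butyldimethylsilyloxy)phenyl]hepta-1,4-dien-3-one | COc1cc(/C=C/C(=O)/C=C(\N)C[C@H](O[Si](C)(C)C(C)(C)C)c2ccc(O[Si](C)(C)C(C)(C)C)cc2)ccc1O[Si](C)(C)C(C)(C)C | intermediate
16 | (1E,7S)-7-(tert-butyldimethylsilyloxy)-1-[4-(tert-butyldimethylsilyloxy)-3-methoxyphenyl]-7-[4-(tert-butyldimethylsilyloxy)phenyl]hept-1-ene-3,5-dione, C3 enol | COc1cc(/C=C/C(O)=C\C(=O)C[C@H](O[Si](C)(C)C(C)(C)C)c2ccc(O[Si](C)(C)C(C)(C)C)cc2)ccc1O[Si](C)(C)C(C)(C)C | intermediate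
17 | (1E,7S)-7-hydroxy-7-(4-hydroxyphenyl)-1-(4-hydroxy-3-methoxyphenyl)hept-1-ene-3,5-dione, C3 enol (CNP0206527.1) | COc1cc(/C=C/C(O)=C\C(=O)C[C@H](O)c2ccc(O)cc2)ccc1O | target

**Totals**
Total step count: 11. Longest linear sequence: 9 steps (steps 1, 2, 3, 4, 5, 8, 9, 10, 11, from compound 1).

**Steps most likely to fail**

**Step 8.** The aliphatic nitrile oxide may dimerise to the furoxan faster than it is captured, because the valuable enyne cannot be used in large excess. The copper enyne acetylide may also homocouple or oligomerise, and background addition at the styrenyl alkene may erode chemoselectivity. The fallback sets out from 8 and keeps the same ring construction but moves the styrene formation behind it. Nitrile oxide 13 is released from 8 with KHCO3 in the presence of a large excess of the cheap, alkene-free dipolarophile diethyl prop-2-yn-1-ylphosphonate. This should give diethyl ({3-[(2S)-2-(tert-butyldimethylsilyloxy)-2-[4-(tert-butyldimethylsilyloxy)phenyl]ethyl]isoxazol-5-yl}methyl)phosphonate F1. Deprotonation of F1 with LiN(SiMe3)2 in THF at −78 °C and Horner–Wadsworth–Emmons olefination with 4-(tert-butyldimethylsilyloxy)-3-methoxybenzaldehyde F2 (from vanillin, TBSCl, imidazole) would then form the C1=C2 bond with E geometry. The route is rejoined at 14.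

**Step 10.** Hydrolysis of the vinylogous amide may be slow, so that acid strong enough to drive it also causes loss of the C7 silyloxy group or 6-endo aza-Michael closure of the amino dienone to a dihydropyridinone. The fallback lowers the oxidation level of the mask and sets out from 10 and 8. Wittig methylenation of 10 (Ph3PCH3Br, KN(SiMe3)2, THF) would give (E)-tert-butyl[4-(buta-1,3-dien-1-yl)-2-methoxyphenoxy]dimethylsilane F3. Copper-free cycloaddition of nitrile oxide 13 (from 8, KHCO3, EtOAc/H2O) at the terminal vinyl group of F3 should give the 5-styryl-4,5-dihydroisoxazole F4 as a mixture of ring epimers, which is of no consequence. Mo(CO)6 in wet MeCN cleaves the N–O bond, and the resulting β-hydroxy imine hydrolyses in the same pot, with no vinylogous amide to resist, to the C3-hydroxy C5-ketone F5. Dess–Martin oxidation of the allylic C3 alcohol of F5 (NaHCO3, CH2Cl2) gives the diketone, and the route is rejoined at 16.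

**Step 11.** The basic fluoride medium may trigger dehydration across C6–C7 or retro-aldol fragmentation as soon as the C7 hydroxyl is free, or the hindered benzylic silyl ether may be cleaved incompletely. The fallback changes the order so that no β-hydroxy ketone meets fluoride; it sets out from 14. Bu4NF in THF removes all three silyl groups while the diketone is still locked in the base-stable ring, giving the triol isoxazole F6. Mo(CO)6 in wet MeCN then gives the amino dienone triol F7, and brief hydrolysis of F7 in dilute aqueous oxalic acid releases the product directly. The route is rejoined at 17.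

**Further compounds**
F1 | step 8 | diethyl ({3-[(2S)-2-(tert-butyldimethylsilyloxy)-2-[4-(tert-butyldimethylsilyloxy)phenyl]ethyl]isoxazol-5-yl}methyl)phosphonate | CCOP(=O)(Cc1cc(C[C@H](O[Si](C)(C)C(C)(C)C)c2ccc(O[Si](C)(C)C(C)(C)C)cc2)no1)OCC
F2 | step 8 | 4-(tert-butyldimethylsilyloxy)-3-methoxybenzaldehyde | COc1cc(C=O)ccc1O[Si](C)(C)C(C)(C)C
F3 | step 10 | (E)-tert-butyl[4-(buta-1,3-dien-1-yl)-2-methoxyphenoxy]dimethylsilane | COc1cc(/C=C/C=C)ccc1O[Si](C)(C)C(C)(C)C
F4 | step 10 | 3-{(S)-2-(tert-butyldimethylsilyloxy)-2-[4-(tert-butyldimethylsilyloxy)phenyl]ethyl}-5-{(E)-2-[4-(tert-butyldimethylsilyloxy)-3-methoxyphenyl]ethenyl}-4,5-dihydroisoxazole (ring epimers) | COc1cc(/C=C/C2CC(C[C@H](O[Si](C)(C)C(C)(C)C)c3ccc(O[Si](C)(C)C(C)(C)C)cc3)=NO2)ccc1O[Si](C)(C)C(C)(C)C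
F5 | step 10 | (1E,7S)-7-(tert-butyldimethylsilyloxy)-1-[4-(tert-butyldimethylsilyloxy)-3-methoxyphenyl]-7-[4-(tert-butyldimethylsilyloxy)phenyl]-3-hydroxyhept-1-en-5-one (C3 epimers) | COc1cc(/C=C/C(O)CC(=O)C[C@H](O[Si](C)(C)C(C)(C)C)c2ccc(O[Si](C)(C)C(C)(C)C)cc2)ccc1O[Si](C)(C)C(C)(C)C
F6 | step 11 | (S,E)-4-{2-[3-(2-hydroxy-2-(4-hydroxyphenyl)ethyl)isoxazol-5-yl]ethenyl}-2-methoxyphenol | COc1cc(/C=C/c2cc(C[C@H](O)c3ccc(O)cc3)no2)ccc1O
F7 | step 11 | (1E,4Z,7S)-5-amino-7-hydroxy-7-(4-hydroxyphenyl)-1-(4-hydroxy-3-methoxyphenyl)hepta-1,4-dien-3-one | COc1cc(/C=C/C(=O)/C=C(\N)C[C@H](O)c2ccc(O)cc2)ccc1O
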